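## The problem

Podocarpusflavone A (24) is a biflavone in which the hydroxyphenyl ring B of a 5,7-dihydroxyflavone (unit 1; ring B atoms primed) is bonded through C3' to C8'' of a 5,7-dihydroxy-4'-methoxyflavone (unit 2; chromone atoms double-primed, anisyl ring triple-primed). The C3'–C8'' bond is flanked by O4' on one ring and by O7'' and the pyranone oxygen O1'' on the other, so it is a tri-ortho-substituted biaryl bond between two electron-rich rings and a poor place to join two finished flavones. There is no stereocentre, so no centre can control another; the task is one of connectivity and of telling oxygens apart. Of the six aryl oxygens outside the pyranone rings, five end as free phenols and only O4''' stays methylated, so every temporary group must leave under conditions that spare an anisole. Ring A of unit 2 is a phloroglucinol whose three oxygens have three fates: O1'' closes the pyranone, O7'' is a phenol beside the biaryl bond, and O5'' must be kept out of the ring closure, because closure through it gives the 6-aryl isomer. The sensitive parts are benzyl ethers on phloroglucinol rings (cleaved or shifted to carbon by Friedel–Crafts Lewis acids), the pyranone rings (opened by hot aqueous base, and open to acid-induced 8-aryl to 6-aryl isomerization once O5'' is free) and the ynol silyl ether needed for the key step (hydrolysed by traces of acid). The key step rests on the substitution of ring B: C1' carries the carbon that becomes C2 of unit 1, C3' the hindered aryl group and C4' an oxygen, which is the 1,3,4 pattern of a benzoate built from C3–C6 of a 2-pyranone-5-carboxylate (C5 becomes C1', C6 C2', C3 C5', C4 C6') and a two-carbon donor alkyne that supplies C3' and C4'.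

## Retrosynthesis

**24 ⇒ 23.** The last step only removes protecting groups: four benzyl–oxygen bonds and the O5''–CH3 bond of 23 are cut. O5'' carries methyl and not a fifth benzyl group because a methyl ether survives the Lewis acid acetylation of ring A (below) and still leaves together with the benzyl groups: it sits peri to C4''=O, where a chelating boron halide removes it, while the methyl on O4''' has no such neighbour. The forward reaction has to tell two aryl methyl ethers apart.

**23 ⇒ 22 ⇒ 18 + 20.** The pyranone of unit 1 is opened at O1–C2 to the 1,3-diketone 22, which is cut at C2–C3 into the ring B carboxylic acid 18 and the acetophenone 20 (one step from 19). Acylation is preferred to a chalcone route for unit 1 because ring B leaves the key step at the carboxyl oxidation level, so no redox adjustment is needed. The cut removes half of the molecule. The forward reaction must acylate carbon, or be able to correct O-acylation by acyl migration.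

**18 ⇒ 17 ⇒ 15 + 16.** The pyranone of unit 2 is opened at O1''–C2'' to the 2'-hydroxychalcone 17, and the enone is cut at C2''=C3'' into the methyl ketone 15 and 4-methoxybenzaldehyde (16), which brings in the one methyl ether that stays. The chalcone route is chosen here because the hydroxide that drives the condensation also frees the carboxylic acid for the next coupling. In 17 the only free hydroxyl on ring A is the one beside the biaryl bond, so ring closure can give only the 8-aryl flavone.

**15 ⇒ 14 ⇒ 13.** Removing the benzyl groups on O7'' and O4' gives 14, and cutting the C4a''–C4'' bond (the acetyl group) gives triol 13. An unsymmetrical ring A with one marked oxygen and two benzyl ethers would need an ortho-selective Fries rearrangement under Lewis acids that attack those ethers. In 13 ring A is instead a symmetric 2-aryl-5-methoxyresorcinol: its two open carbons (the future C4a'' and C6'') are equivalent, so acetylation has no regiochemical choice, and no benzyl ether is present on the electron-rich ring. Once in place, the acetyl group marks its neighbouring hydroxyl by hydrogen bonding as the future O1'', and benzylation takes the two other hydroxyls. The forward demand is mono-acylation and a chelation-controlled alkylation.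

**13 ⇒ 11 ⇒ 8 + 9.** Desilylation and loss of two methoxymethyl groups relate 13 to 11 (through 12). Compound 11 is cut at C2'–C3' and C4'–C5', the two bonds that close ring B from methyl coumalate (9) and the ynol silyl ether 8 (through lactone 10). The neighbouring cut, through the C3'–C8'' bond itself, would need a cross-coupling with three ortho substituents. The chosen cut builds the benzene ring around the hindered aryl group and delivers in one step both the ester that becomes C2 of unit 1 and the oxygen on C4'. The precursors are a commercial pyranone and a monoaryl alkyne. The forward reaction must join the aryl-bearing alkyne carbon to C6 of the pyranone.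

**8 ⇒ 5 ⇒ 4 ⇒ 2 ⇒ 1.** The silicon–oxygen and oxygen–alkyne bonds of 8 lead back to the terminal alkyne 5 (oxygen transfer to acetylide 6, silylation of ynolate 7). Alkyne 5 comes from aldehyde 4 by one-carbon homologation, 4 from 2 by formylation of aryllithium 3, and 2 from 5-methoxyresorcinol (1). The methoxymethyl groups direct the lithiation to the carbon between them, survive base and heat up to the key step, and then leave together in mild acid. Each step is one functional group change on a symmetric arene.

## Roads not taken

**Alternative 1:** The cut runs through the pyranone of unit 1 (O1–C8a, C4a–C4 and O1–C2). Ring A of unit 1 comes as an aryne released by fluoride from the silylaryl triflate A2, and C2–C4 come as the propiolic acid A1 that ring B of a finished unit 2 carries. In the forward step the carboxylate adds to the aryne carbon remote from the alkoxy group, the aryl anion attacks the carbonyl, and the resulting ortho-acyl phenoxide closes onto the ynone to give A3.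
- Merits: the chromone of unit 1 forms in one operation under nearly neutral conditions, the aryne polarization sets the regiochemistry, and A3 carries benzyl ethers only, so the last step is a plain debenzylation. In these respects it is better than the chosen plan, which needs steps 12 and 13 for the same ring and must remove a peri methyl ether at the end.
- Weak points: A1 already contains the C3'–C8'' bond, so the hardest bond is left to a hindered cross-coupling. A1 and A2 each need several steps. Proton transfer from the acid to the aryl anion diverts material to an aryl ester, and the ynone may close 5-exo to an aurone.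
- Comparison: the chosen plan sets against this a solution of the biaryl bond itself and cheap precursors.

**Alternative 2:** The cut removes the whole chromone of unit 2 (C4a''–C8a'', C7''–C8'' and C5''–O) and leads to triyne A4, a siloxy-1,3-diyne tethered through an enone and an enol ether oxygen to an aryl ynol ether. Heating should bring about an intramolecular hexadehydro-Diels–Alder reaction; the aryne across C5''–C6'' is trapped by a carboxylic acid solvent with oxygen on C5'', giving A5.
- Merits: the pyranone and the benzene ring form in one step and the three ring A oxygens arrive as acetate, silyl ether and ring oxygen, so the 6-aryl or 8-aryl question never arises and no Friedel–Crafts step is needed. Here it is better than the chosen plan, which spends steps 6–10 on the same result.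
- Weak points: A4 combines an alkynyl vinyl ether, a siloxydiyne and a cross-conjugated ynone, has no reliable preparation and would be long to make and hard to store. The cycloaddition temperature is in the range where ynol silyl ethers rearrange to silylketenes. The sense of aryne trapping is steered only by the neighbouring siloxy group.
- Comparison: the chosen plan sets against this storable precursors and classical flavonoid steps after the key step.

**Alternative 3:** The cut runs through ring A of unit 2 (C8a''–C8'', C6''–C7'' and C4a''–C8a'') and leads to the cyclobutenone A7 and the aryl ynol silyl ether A6. Heat opens A7 to a vinylketene, which adds [2+2] to A6; the adduct reopens, electrocyclizes and tautomerizes to A8.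
- Merits: it uses the same kind of ynol silyl ether as the chosen plan, but ring A comes out with three different oxygens: free hydroxyl at the future O1'', silyl ether at O7'', ethyl ether at O5''. This is better than the chosen plan, which gets the same differentiation only through the symmetric ring and the hydrogen-bond argument of steps 7 and 8.
- Weak points: ring A of A8 is unsymmetrical, so the acetyl group must be placed by an ortho-specific Fries rearrangement with a silyl ether on the ring. Ring B arrives with bromine where the carboxyl carbon is needed, so a carbonylation is added. A7 is a specialty reagent.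
- Comparison: the length is similar. The chosen plan sets against it a commercial pyranone, a ring B that already holds the carboxyl carbon, and an acetylation without regiochemical choice.

Key step: step 5

Remark on the chemistry: the target is written without a stereodescriptor, so the C3'–C8'' axis is taken as not configurationally fixed and no control of axial chirality is planned.

## Route

Step 1
Reactants: 1 5-methoxyresorcinol (3,5-dihydroxyanisole)
Product: 2 1-methoxy-3,5-bis(methoxymethoxy)benzene
Conditions: MOMCl (2.5 equiv), iPr2NEt (3 equiv), CH2Cl2, 0 °C to rt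
Reagents that add atoms: chloromethyl methyl ether, COCCl
Why: O-alkylation of both phenols with an α-chloro ether and an amine base (acetal protection); the methoxymethyl groups are chosen because they direct the lithiation of step 2 and leave in mild acid in step 6.

Step 2
Reactants: 2 1-methoxy-3,5-bis(methoxymethoxy)benzene
Product: 4 4-methoxy-2,6-bis(methoxymethoxy)benzaldehyde, via aryllithium 3 (not isolated)
Conditions: n-BuLi (1.1 equiv), TMEDA, THF, 0 °C; DMF, 0 °C to rt; H2O
Reagents that add atoms: N,N-dimethylformamide, CN(C)C=O
Why: Directed ortho-metalation followed by Bouveault formylation; the C–H between the two methoxymethoxy groups is flanked by two chelating directors, each stronger than methoxy, so it should be lithiated in preference to the two sites flanked by methoxy and one methoxymethoxy group.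

Step 3
Reactants: 4 4-methoxy-2,6-bis(methoxymethoxy)benzaldehyde
Product: 5 2-ethynyl-5-methoxy-1,3-bis(methoxymethoxy)benzene
Conditions: dimethyl (1-diazo-2-oxopropyl)phosphonate (1.5 equiv), K2CO3, MeOH, rt
Reagents that add atoms: dimethyl (1-diazo-2-oxopropyl)phosphonate, CC(=O)C(=[N+]=[N-])P(=O)(OC)OC
Why: Seyferth–Gilbert homologation with the Ohira–Bestmann reagent turns the non-enolizable aldehyde into the terminal alkyne under mild carbonate conditions that leave the acetals alone; the electron-rich aldehyde should react slowly, so excess reagent and a long reaction time are planned.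

Step 4
Reactants: 5 2-ethynyl-5-methoxy-1,3-bis(methoxymethoxy)benzene
Product: 8 triisopropyl({[4-methoxy-2,6-bis(methoxymethoxy)phenyl]ethynyl}oxy)silane, via lithium acetylide 6 (not isolated), via lithium ynolate 7 (not isolated)
Conditions: LiN(SiMe3)2, THF, −78 °C; t-BuOOLi (from t-BuOOH and LiN(SiMe3)2), −78 to 0 °C; iPr3SiOTf, −78 to 0 °C
Reagents that add atoms: tert-butyl hydroperoxide, CC(C)(C)OO; triisopropylsilyl trifluoromethanesulfonate, CC(C)[Si](C(C)C)(C(C)C)OS(=O)(=O)C(F)(F)F
Why: Julia-type oxidation of a lithium acetylide by lithium tert-butyl peroxide gives the ynolate, which the bulky silyl triflate should take on oxygen (the one-pot route to aryl siloxyalkynes); the acetals and the methyl ether are inert, and 8 should be passed quickly through base-washed silica and used at once.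

Step 5
Reactants: 8 triisopropyl({[4-methoxy-2,6-bis(methoxymethoxy)phenyl]ethynyl}oxy)silane; 9 methyl coumalate (methyl 2-oxo-2H-pyran-5-carboxylate)
Product: 11 methyl 3-[4-methoxy-2,6-bis(methoxymethoxy)phenyl]-4-[(triisopropylsilyl)oxy]benzoate, via bicyclic lactone 10 (not isolated)
Conditions: 9 (1.5 equiv), toluene, 110 °C, sealed tube
Reagents that add atoms: none
Why: The oxygen-raised HOMO of the siloxyalkyne and the low LUMO of the 2-pyranone-5-carboxylate should combine in an inverse-electron-demand [4+2] cycloaddition across C3 and C6 of the pyranone, probably asynchronous, with bonding to C6 in advance. The bridged lactone 10 then loses CO2 by retro-[4+2], which is irreversible and makes ring B aromatic. The closest known reaction type is the Diels–Alder and decarboxylation sequence of methyl coumalate and related 2-pyranones with ynamines, alkoxyalkynes and enol ethers to give benzoates. Ring B is closed by a six-membered pericyclic cycloaddition that forms C2'–C3' and C4'–C5', followed by cycloreversion; the two bridgehead stereocentres of 10 vanish on aromatization, so nothing stereochemical has to be controlled. The selectivity needed is regiochemical: the alkyne carbon β to the siloxy group, which bears the aryl ring, must bond to C6, so that oxygen ends para and the aryl group meta to the ester; the opposite sense would give the 4-aryl-3-siloxybenzoate. The substrate secures this because the largest HOMO coefficient of the ynol ether lies on the aryl-bearing carbon and the largest LUMO coefficient of the pyranone on C6, the carbon β to the ester and at the end of the vinylogous lactone. The triisopropylsilyl group is the one that best resists the thermal shift of silicon to carbon, and the sp carbon keeps the di-ortho-substituted aryl ring out of the way of the approaching diene.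

Step 6
Reactants: 11 methyl 3-[4-methoxy-2,6-bis(methoxymethoxy)phenyl]-4-[(triisopropylsilyl)oxy]benzoate
Product: 13 methyl 3-(2,6-dihydroxy-4-methoxyphenyl)-4-hydroxybenzoate, via phenol 12 (not isolated)
Conditions: Bu4NF, THF, 0 °C; then conc. HCl, MeOH, 50 °C
Reagents that add atoms: none
Why: Fluoride cleaves the aryl silyl ether, and acid-catalysed acetal exchange with methanol then removes both methoxymethyl groups as dimethoxymethane, which keeps formaldehyde equivalents away from the electron-rich ring; the methyl ester and the methyl ether are untouched, and ring A becomes a symmetric free resorcinol for step 7.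

Step 7
Reactants: 13 methyl 3-(2,6-dihydroxy-4-methoxyphenyl)-4-hydroxybenzoate
Product: 14 methyl 3-(3-acetyl-2,6-dihydroxy-4-methoxyphenyl)-4-hydroxybenzoate
Conditions: AcOH, BF3·OEt2 (3 equiv), 85 °C; then aq. NaOAc
Reagents that add atoms: acetic acid, CC(=O)O
Why: Friedel–Crafts C-acetylation of a resorcinol monomethyl ether ring with acetic acid and BF3 (Nencki-type); the two open ring A carbons are equivalent by symmetry and each is ortho and para to a free hydroxyl, ring B is deactivated by its ester, no benzyl ether is present, and the boron chelate of the product should resist a second acylation.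

Step 8
Reactants: 14 methyl 3-(3-acetyl-2,6-dihydroxy-4-methoxyphenyl)-4-hydroxybenzoate
Product: 15 methyl 3-[3-acetyl-6-(benzyloxy)-2-hydroxy-4-methoxyphenyl]-4-(benzyloxy)benzoate
Conditions: BnBr (2.2 equiv), K2CO3, acetone, reflux
Reagents that add atoms: benzyl bromide, BrCc1ccccc1
Why: Williamson etherification with the selectivity known for 2,4-dihydroxyacetophenones: the hydroxyl hydrogen-bonded to the acetyl carbonyl is the least nucleophilic, so two equivalents of halide should take the ring B phenol and the ring A hydroxyl para to the acetyl group and leave the future O1'' free.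

Step 9
Reactants: 15 methyl 3-[3-acetyl-6-(benzyloxy)-2-hydroxy-4-methoxyphenyl]-4-(benzyloxy)benzoate; 16 4-methoxybenzaldehyde
Product: 17 4-(benzyloxy)-3-{6-(benzyloxy)-2-hydroxy-4-methoxy-3-[(2E)-3-(4-methoxyphenyl)prop-2-enoyl]phenyl}benzoic acid
Conditions: KOH (50% aq.), EtOH, rt to 50 °C; then aq. HCl to pH 2
Reagents that add atoms: potassium hydroxide, [K+].[OH-]
Why: Claisen–Schmidt condensation of the methyl ketone with a non-enolizable aldehyde, with E1cB loss of water to the thermodynamically favoured E-enone; the same hydroxide saponifies the methyl benzoate, which is wanted for step 12, and benzyl and methyl ethers are stable to it.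

Step 10
Reactants: 17 4-(benzyloxy)-3-{6-(benzyloxy)-2-hydroxy-4-methoxy-3-[(2E)-3-(4-methoxyphenyl)prop-2-enoyl]phenyl}benzoic acid
Product: 18 4-(benzyloxy)-3-[7-(benzyloxy)-5-methoxy-2-(4-methoxyphenyl)-4-oxo-4H-chromen-8-yl]benzoic acid
Conditions: I2 (10 mol %), DMSO, 120 °C
Reagents that add atoms: none
Why: Iodine-catalysed oxidative cyclization of a 2'-hydroxychalcone in DMSO (oxa-Michael closure, α-iodination, loss of HI, reoxidation of HI by the sulfoxide); O5'' is methylated, so only the hydroxyl beside the biaryl bond can close and the 8-aryl flavone is the only constitution open.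

Step 11
Reactants: 19 2',4',6'-trihydroxyacetophenone
Product: 20 1-[2,4-bis(benzyloxy)-6-hydroxyphenyl]ethan-1-one
Conditions: BnBr (2.1 equiv), K2CO3, acetone, reflux
Reagents that add atoms: benzyl bromide, BrCc1ccccc1
Why: Selective double Williamson etherification of phloroacetophenone: the para hydroxyl and one ortho hydroxyl react, and the remaining ortho hydroxyl is chelated to the ketone and stays free, as the ring A nucleophile of unit 1 requires.

Step 12
Reactants: 18 4-(benzyloxy)-3-[7-(benzyloxy)-5-methoxy-2-(4-methoxyphenyl)-4-oxo-4H-chromen-8-yl]benzoic acid; 20 1-[2,4-bis(benzyloxy)-6-hydroxyphenyl]ethan-1-one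
Product: 22 1-[2,4-bis(benzyloxy)-6-hydroxyphenyl]-3-{4-(benzyloxy)-3-[7-(benzyloxy)-5-methoxy-2-(4-methoxyphenyl)-4-oxo-4H-chromen-8-yl]phenyl}propane-1,3-dione, via acid chloride 21 (not isolated)
Conditions: 18, (COCl)2, DMF (cat.), CH2Cl2, 0 °C to rt, concentrate; 20, LiN(SiMe3)2 (3.2 equiv), THF, −78 °C, then 21, −78 °C to rt; aq. HCl
Reagents that add atoms: none
Why: Acid chloride formation with oxalyl chloride, then Claisen-type C-acylation of the lithium phenoxide enolate of the ortho-hydroxyacetophenone (the one-pot variant of the Baker–Venkataraman sequence); material acylated on oxygen should rearrange to the same 1,3-diketone under the excess base, and the finished flavone has no acidic hydrogen.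

Step 13
Reactants: 22 1-[2,4-bis(benzyloxy)-6-hydroxyphenyl]-3-{4-(benzyloxy)-3-[7-(benzyloxy)-5-methoxy-2-(4-methoxyphenyl)-4-oxo-4H-chromen-8-yl]phenyl}propane-1,3-dione
Product: 23 5,7-bis(benzyloxy)-2-{4-(benzyloxy)-3-[7-(benzyloxy)-5-methoxy-2-(4-methoxyphenyl)-4-oxo-4H-chromen-8-yl]phenyl}-4H-chromen-4-one
Conditions: TsOH·H2O (20 mol %), toluene, 90 °C
Reagents that add atoms: none
Why: Acid-catalysed cyclodehydration of an ortho-hydroxyaryl 1,3-diketone (hemiketal formation, then loss of water) closes the pyranone of unit 1; O5'' is still methylated, so unit 2 cannot isomerize by ring opening, and partial loss of a benzyl group would be harmless because step 14 removes them all.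

Step 14
Reactants: 23 5,7-bis(benzyloxy)-2-{4-(benzyloxy)-3-[7-(benzyloxy)-5-methoxy-2-(4-methoxyphenyl)-4-oxo-4H-chromen-8-yl]phenyl}-4H-chromen-4-one
Product: 24 podocarpusflavone A, 5,7-dihydroxy-8-[5-(5,7-dihydroxy-4-oxo-4H-chromen-2-yl)-2-hydroxyphenyl]-2-(4-methoxyphenyl)-4H-chromen-4-one
Conditions: BCl3 (excess), C6HMe5, CH2Cl2, −78 °C to rt; MeOH
Reagents that add atoms: none
Why: Lewis acid ether cleavage: BCl3 removes aryl benzyl ethers at low temperature with pentamethylbenzene as trap for the benzyl cation, and on warming it removes the methyl ether peri to C4''=O through the boron chelate; the methoxy group on C4''' has no chelating neighbour and should stay.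

## Compound list

1 | 5-methoxyresorcinol | COc1cc(O)cc(O)c1 | starting material
2 | 1-methoxy-3,5-bis(methoxymethoxy)benzene | COCOc1cc(OC)cc(OCOC)c1 | intermediate
3 | [4-methoxy-2,6-bis(methoxymethoxy)phenyl]lithium | [Li]c1c(OCOC)cc(OC)cc1OCOC | intermediate
4 | 4-methoxy-2,6-bis(methoxymethoxy)benzaldehyde | O=Cc1c(OCOC)cc(OC)cc1OCOC | intermediate
5 | 2-ethynyl-5-methoxy-1,3-bis(methoxymethoxy)benzene | C#Cc1c(OCOC)cc(OC)cc1OCOC | intermediate
6 | lithium [4-methoxy-2,6-bis(methoxymethoxy)phenyl]acetylide | [Li]C#Cc1c(OCOC)cc(OC)cc1OCOC | intermediate
7 | lithium 2-[4-methoxy-2,6-bis(methoxymethoxy)phenyl]ethynolate | [Li]OC#Cc1c(OCOC)cc(OC)cc1OCOC | intermediate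
8 | triisopropyl({[4-methoxy-2,6-bis(methoxymethoxy)phenyl]ethynyl}oxy)silane | CC(C)[Si](C(C)C)(C(C)C)OC#Cc1c(OCOC)cc(OC)cc1OCOC | intermediate
9 | methyl coumalate | COC(=O)C1=COC(=O)C=C1 | starting material
10 | methyl 7-[4-methoxy-2,6-bis(methoxymethoxy)phenyl]-3-oxo-8-[(triisopropylsilyl)oxy]-2-oxabicyclo[2.2.2]octa-5,7-diene-6-carboxylate (racemic) | COC(=O)C1=CC2C(=O)OC1C(c1c(OCOC)cc(OC)cc1OCOC)=C2O[Si](C(C)C)(C(C)C)C(C)C | intermediate
11 | methyl 3-[4-methoxy-2,6-bis(methoxymethoxy)phenyl]-4-[(triisopropylsilyl)oxy]benzoate | COC(=O)c1ccc(O[Si](C(C)C)(C(C)C)C(C)C)c(c1)-c1c(OCOC)cc(OC)cc1OCOC | intermediate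
12 | methyl 4-hydroxy-3-[4-methoxy-2,6-bis(methoxymethoxy)phenyl]benzoate | COC(=O)c1ccc(O)c(c1)-c1c(OCOC)cc(OC)cc1OCOC | intermediate
13 | methyl 3-(2,6-dihydroxy-4-methoxyphenyl)-4-hydroxybenzoate | COC(=O)c1ccc(O)c(c1)-c1c(O)cc(OC)cc1O | intermediate
14 | methyl 3-(3-acetyl-2,6-dihydroxy-4-methoxyphenyl)-4-hydroxybenzoate | COC(=O)c1ccc(O)c(c1)-c1c(O)cc(OC)c(C(C)=O)c1O | intermediate
15 | methyl 3-[3-acetyl-6-(benzyloxy)-2-hydroxy-4-methoxyphenyl]-4-(benzyloxy)benzoate | COC(=O)c1ccc(OCc2ccccc2)c(c1)-c1c(OCc2ccccc2)cc(OC)c(C(C)=O)c1O | intermediate
16 | 4-methoxybenzaldehyde | COc1ccc(C=O)cc1 | starting material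
17 | 4-(benzyloxy)-3-{6-(benzyloxy)-2-hydroxy-4-methoxy-3-[(2E)-3-(4-methoxyphenyl)prop-2-enoyl]phenyl}benzoic acid | OC(=O)c1ccc(OCc2ccccc2)c(c1)-c1c(OCc2ccccc2)cc(OC)c(C(=O)/C=C/c2ccc(OC)cc2)c1O | intermediate
18 | 4-(benzyloxy)-3-[7-(benzyloxy)-5-methoxy-2-(4-methoxyphenyl)-4-oxo-4H-chromen-8-yl]benzoic acid | COc1ccc(cc1)-c1cc(=O)c2c(OC)cc(OCc3ccccc3)c(-c3cc(C(O)=O)ccc3OCc3ccccc3)c2o1 | intermediate
19 | 2',4',6'-trihydroxyacetophenone | CC(=O)c1c(O)cc(O)cc1O | starting material
20 | 1-[2,4-bis(benzyloxy)-6-hydroxyphenyl]ethan-1-one | CC(=O)c1c(O)cc(OCc2ccccc2)cc1OCc1ccccc1 | intermediate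
21 | 4-(benzyloxy)-3-[7-(benzyloxy)-5-methoxy-2-(4-methoxyphenyl)-4-oxo-4H-chromen-8-yl]benzoyl chloride | COc1ccc(cc1)-c1cc(=O)c2c(OC)cc(OCc3ccccc3)c(-c3cc(C(Cl)=O)ccc3OCc3ccccc3)c2o1 | intermediate
22 | 1-[2,4-bis(benzyloxy)-6-hydroxyphenyl]-3-{4-(benzyloxy)-3-[7-(benzyloxy)-5-methoxy-2-(4-methoxyphenyl)-4-oxo-4H-chromen-8-yl]phenyl}propane-1,3-dione | COc1ccc(cc1)-c1cc(=O)c2c(OC)cc(OCc3ccccc3)c(-c3cc(C(=O)CC(=O)c4c(O)cc(OCc5ccccc5)cc4OCc4ccccc4)ccc3OCc3ccccc3)c2o1 | intermediate
23 | 5,7-bis(benzyloxy)-2-{4-(benzyloxy)-3-[7-(benzyloxy)-5-methoxy-2-(4-methoxyphenyl)-4-oxo-4H-chromen-8-yl]phenyl}-4H-chromen-4-one | COc1ccc(cc1)-c1cc(=O)c2c(OC)cc(OCc3ccccc3)c(-c3cc(-c4cc(=O)c5c(OCc6ccccc6)cc(OCc6ccccc6)cc5o4)ccc3OCc3ccccc3)c2o1 | intermediate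
24 | podocarpusflavone A | COc1ccc(-c2cc(=O)c3c(O)cc(O)c(-c4cc(-c5cc(=O)c6c(O)cc(O)cc6o5)ccc4O)c3o2)cc1 | target

## Step count and weak points

Total: 14 steps. Longest linear sequence: 13 steps (steps 1–10 and 12–14, from 1); step 11 is a one-step side branch.

**Step 5 (key step).** The cycloaddition may be outrun by decay of the ynol silyl ether: a thermal silyl shift to a silylketene, or hydrolysis by adventitious acid. The two ortho acetal groups also slow the approach to the aryl-bearing carbon. A stepwise addition could close to a four-membered ring instead of the bridged lactone. Regiocontrol could erode if the trioxygenated aryl ring polarizes the alkyne against the siloxy group.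
Fallback: make the same biaryl bond by cross-coupling; this gives up the ring-forming logic but reaches the same compound. It sets out from 2. The lithiation of step 2 is followed by ZnCl2 to give [4-methoxy-2,6-bis(methoxymethoxy)phenyl]zinc chloride F1. Commercial methyl 3-bromo-4-hydroxybenzoate is silylated (iPr3SiCl, imidazole, DMF) to methyl 3-bromo-4-[(triisopropylsilyl)oxy]benzoate F2. Negishi coupling of F1 with F2 (Pd(OAc)2 and SPhos, reduced in the flask to the active zerovalent palladium, THF, 60 °C) comes back to the route at 11.

**Step 4.** Oxygen transfer to the hindered, electron-rich acetylide may be incomplete; the ynolate may be silylated on carbon; the product may hydrolyse during isolation.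
Fallback: reach the ynolate by rearrangement instead of oxidation. It sets out from 4. Addition of LiCHBr2 (from CH2Br2 and LiN(iPr)2, THF, −78 °C) gives 2,2-dibromo-1-[4-methoxy-2,6-bis(methoxymethoxy)phenyl]ethan-1-ol F3 (racemic). Dess–Martin oxidation gives 2,2-dibromo-1-[4-methoxy-2,6-bis(methoxymethoxy)phenyl]ethan-1-one F4. LiN(SiMe3)2 and then n-BuLi trigger the Kowalski rearrangement (bromine–lithium exchange on the dibromoenolate, 1,2-shift of the aryl group) to ynolate 7, which is silylated with iPr3SiOTf as before. The sequence comes back at 8.

**Step 12.** Acylation on the phenoxide oxygen, double acylation, or proton transfer from the product diketone to unreacted enolate may leave mixtures; the acid chloride of a large, poorly soluble flavone may react slowly at −78 °C.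
Fallback: stage the process. It sets out from 18 and 20. Carbodiimide esterification (EDC·HCl, DMAP, CH2Cl2) gives 2-acetyl-3,5-bis(benzyloxy)phenyl 4-(benzyloxy)-3-[7-(benzyloxy)-5-methoxy-2-(4-methoxyphenyl)-4-oxo-4H-chromen-8-yl]benzoate F5, which is isolated and then rearranged by intramolecular acyl transfer (Baker–Venkataraman, LiN(SiMe3)2, THF, −20 °C to rt). It comes back at 22.

**Step 14.** Benzyl cations may alkylate the phloroglucinol carbons if trapping is slow. The peri demethylation may lag behind debenzylation, or long exposure may begin to cleave the anisole.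
Fallback: separate the two cleavages. It sets out from 23. Hydrogenolysis (H2, Pd/C, THF–MeOH) removes the four benzyl groups and gives 5''-O-methylpodocarpusflavone A F6. The peri methyl ether is then cleaved alone with AlCl3 in MeCN, directed by chelation to C4''=O. It comes back at 24.

## Further compounds

F1 | step 5 | [4-methoxy-2,6-bis(methoxymethoxy)phenyl]zinc chloride | Cl[Zn]c1c(OCOC)cc(OC)cc1OCOC
F2 | step 5 | methyl 3-bromo-4-[(triisopropylsilyl)oxy]benzoate | COC(=O)c1ccc(O[Si](C(C)C)(C(C)C)C(C)C)c(Br)c1
F3 | step 4 | 2,2-dibromo-1-[4-methoxy-2,6-bis(methoxymethoxy)phenyl]ethan-1-ol (racemic) | OC(C(Br)Br)c1c(OCOC)cc(OC)cc1OCOC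
F4 | step 4 | 2,2-dibromo-1-[4-methoxy-2,6-bis(methoxymethoxy)phenyl]ethan-1-one | O=C(C(Br)Br)c1c(OCOC)cc(OC)cc1OCOC
F5 | step 12 | 2-acetyl-3,5-bis(benzyloxy)phenyl 4-(benzyloxy)-3-[7-(benzyloxy)-5-methoxy-2-(4-methoxyphenyl)-4-oxo-4H-chromen-8-yl]benzoate | COc1ccc(cc1)-c1cc(=O)c2c(OC)cc(OCc3ccccc3)c(-c3cc(C(=O)Oc4cc(OCc5ccccc5)cc(OCc5ccccc5)c4C(C)=O)ccc3OCc3ccccc3)c2o1
F6 | step 14 | 5''-O-methylpodocarpusflavone A | COc1ccc(-c2cc(=O)c3c(OC)cc(O)c(-c4cc(-c5cc(=O)c6c(O)cc(O)cc6o5)ccc4O)c3o2)cc1
A1 | alternative 1 | 3-{4-(benzyloxy)-3-[5,7-bis(benzyloxy)-2-(4-methoxyphenyl)-4-oxo-4H-chromen-8-yl]phenyl}prop-2-ynoic acid | COc1ccc(cc1)-c1cc(=O)c2c(OCc3ccccc3)cc(OCc3ccccc3)c(-c3cc(C#CC(O)=O)ccc3OCc3ccccc3)c2o1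
A2 | alternative 1 | 3,5-bis(benzyloxy)-2-(trimethylsilyl)phenyl trifluoromethanesulfonate | C[Si](C)(C)c1c(OCc2ccccc2)cc(OCc2ccccc2)cc1OS(=O)(=O)C(F)(F)F
A3 | alternative 1 | penta-O-benzyl podocarpusflavone A | COc1ccc(-c2cc(=O)c3c(OCc4ccccc4)cc(OCc4ccccc4)c(-c4cc(-c5cc(=O)c6c(OCc7ccccc7)cc(OCc7ccccc7)cc6o5)ccc4OCc4ccccc4)c3o2)cc1
A4 | alternative 2 | methyl 4-(benzyloxy)-3-[({(1Z)-1-(4-methoxyphenyl)-3-oxo-7-[(triisopropylsilyl)oxy]hept-1-ene-4,6-diyn-1-yl}oxy)ethynyl]benzoate | COc1ccc(cc1)/C(OC#Cc1cc(C(=O)OC)ccc1OCc1ccccc1)=C/C(=O)C#CC#CO[Si](C(C)C)(C(C)C)C(C)C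
A5 | alternative 2 | methyl 3-[5-acetoxy-4'-methoxy-7-(triisopropylsiloxy)flavon-8-yl]-4-(benzyloxy)benzoate | COc1ccc(cc1)-c1cc(=O)c2c(OC(C)=O)cc(O[Si](C(C)C)(C(C)C)C(C)C)c(-c3cc(C(=O)OC)ccc3OCc3ccccc3)c2o1
A6 | alternative 3 | ({[2-(benzyloxy)-5-bromophenyl]ethynyl}oxy)triisopropylsilane | CC(C)[Si](C(C)C)(C(C)C)OC#Cc1cc(Br)ccc1OCc1ccccc1
A7 | alternative 3 | 3-ethoxycyclobut-2-en-1-one | CCOC1=CC(=O)C1
A8 | alternative 3 | 2-[2-(benzyloxy)-5-bromophenyl]-5-ethoxy-3-(triisopropylsiloxy)phenol | Oc1cc(OCC)cc(O[Si](C(C)C)(C(C)C)C(C)C)c1-c1cc(Br)ccc1OCc1ccccc1
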